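**Retrosynthetic overview**

1. Last disconnection: the C(=O)–CH= bond of the cycloheptenone (ring ketone carbon to the β-carbon of the ring enal). This leads to seco-aldehyde 15, in which a cyclopropyl formyl group faces a β-(tert-butylsulfanyl) enal. In the forward sense an acyl radical adds and tBuS• leaves, so two acceptor carbons are joined by radical polarity reversal.
2. Enabling feature: the formyl carbon sits on the cyclopropane CH that is cis to the pyranyl group, and the enal sits on pyran C3, cis to the cyclopropyl group on C4. The two cis-locked small rings hold the reacting carbons within reach, and the sulfanyl group on the enal β-carbon is a radical leaving group and chain carrier.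
3. 15 comes from terminal alkyne 14, CO and tBuSH (radical thioformylation). The two acetates of 14 come from a silyl acetal, a formyl group and a nitrile (DIBAL, then acetylation and fluoride-triggered anomeric acetylation with retention).
4. The dihydropyran comes from a domino Knoevenagel/inverse-demand hetero-Diels–Alder reaction of cyano aldehyde 4, malondialdehyde 8 and (Z)-silyloxyenyne 7, which sets pyran C2, C3 and C4 (all cis) relative to the cyclopropane.
5. Ring order: cyclopropane (bought as lactone 1, both CH centres) → dihydropyran (step 4) → cycloheptenone (step 8, last).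

Key step: step 8

Remark: lactone 1 (both antipodes are sold as chiral cyclopropane building blocks), but-3-yn-1-ol 5 and malondialdehyde tetrabutylammonium salt 8 are taken as purchasable.
Remark: pyran locants in the text are O1, C2 (acetal), C3, C4, C5 (bears the C1 side chain) and C6 (=CH–O).

**Route**

Step 1
Reactants: 1 (1S,5R)-6,6-dimethyl-3-oxabicyclo[3.1.0]hexan-2-one
Product: 3 (1S,3R)-3-(hydroxymethyl)-2,2-dimethylcyclopropane-1-carbonitrile, via hydroxy amide 2 (not isolated)
Conditions: AlMe3 (3.5 equiv), NH3 (3.5 equiv; gives Me2AlNH2), xylenes, 25 → 130 °C; aq. KNaC4H4O6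
Reagents that add atoms: ammonia, N
Why: Weinreb-type aminolysis of the lactone by Me2AlNH2 followed by dehydration of the primary amide by the excess aluminium reagent at 130 °C (the known one-pot ester-to-nitrile conversion) should give the cis hydroxy nitrile, both cyclopropane stereocentres coming unchanged from 1 because neither ring C–H is acidified under these Lewis-acidic conditions.

Step 2
Reactants: 3 (1S,3R)-3-(hydroxymethyl)-2,2-dimethylcyclopropane-1-carbonitrile
Product: 4 (1S,3R)-3-formyl-2,2-dimethylcyclopropane-1-carbonitrile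
Conditions: Dess–Martin periodinane (1.2 equiv), CH2Cl2, 0 → 25 °C
Reagents that add atoms: none
Why: Dess–Martin oxidation of the primary alcohol is neutral and fast, so the cis aldehyde should form without epimerisation of the cyclopropane carbon next to it and without hydration or cyclisation of the neighbouring nitrile.

Step 3
Reactants: 5 but-3-yn-1-ol
Product: 7 tert-butyl[(1Z)-but-1-en-3-yn-1-yloxy]dimethylsilane, via but-3-ynal 6 (not isolated)
Conditions: Dess–Martin periodinane (1.1 equiv), CH2Cl2, 0 °C; filter (pentane); then Et3N (3 equiv), TBSOTf (1.2 equiv), CH2Cl2, −78 → 0 °C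
Reagents that add atoms: tert-butyldimethylsilyl trifluoromethanesulfonate, CC(C)(C)[Si](C)(C)OS(=O)(=O)C(F)(F)F
Why: Dess–Martin oxidation gives the ynal without base (no drift to the allenal) and soft enolisation with TBSOTf and Et3N (silyl enol ether formation) should then trap it as the conjugated enol ether, the Z isomer being expected to prevail as is usual for aldehyde-derived silyl enol ethers made this way and any E isomer being removed by distillation.

Step 4
Reactants: 4 (1S,3R)-3-formyl-2,2-dimethylcyclopropane-1-carbonitrile, 8 malondialdehyde tetrabutylammonium salt, 7 tert-butyl[(1Z)-but-1-en-3-yn-1-yloxy]dimethylsilane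
Product: 10 (1S,3R)-3-[(2S,3R,4R)-2-{[tert-butyl(dimethyl)silyl]oxy}-3-ethynyl-5-formyl-3,4-dihydro-2H-pyran-4-yl]-2,2-dimethylcyclopropane-1-carbonitrile, via alkylidene malonaldehyde 9 (not isolated)
Conditions: 8 (1.1 equiv), AcOH (1.1 equiv), ethylenediammonium diacetate (0.05 equiv), 4 Å MS, CH2Cl2, 0 °C; then 7 (2 equiv), 0 → 25 °C
Reagents that add atoms: none
Why: Domino Knoevenagel condensation and inverse-electron-demand hetero-Diels–Alder reaction (Tietze reaction): the alkylidene malonaldehyde 9 is a very electron-poor 1-oxadiene in which either formyl group can serve, the Z geometry of enol ether 7 places silyloxy and ethynyl groups cis on pyran C2 and C3, the endo position of the silyloxy group places both cis to the cyclopropyl group on C4, and the face of 9 is chosen by its allylic-strain-controlled conformer (cyclopropane C–H eclipsing the alkylidene bond), in which the side of the slim linear nitrile is open while the other side is shielded by the syn methyl group of the CMe2 carbon.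

Step 5
Reactants: 10 (1S,3R)-3-[(2S,3R,4R)-2-{[tert-butyl(dimethyl)silyl]oxy}-3-ethynyl-5-formyl-3,4-dihydro-2H-pyran-4-yl]-2,2-dimethylcyclopropane-1-carbonitrile
Product: 12 (1S,3R)-3-[(2S,3R,4R)-2-{[tert-butyl(dimethyl)silyl]oxy}-3-ethynyl-5-(hydroxymethyl)-3,4-dihydro-2H-pyran-4-yl]-2,2-dimethylcyclopropane-1-carbaldehyde, via aldimine 11 (not isolated)
Conditions: iBu2AlH (3 equiv), CH2Cl2, −78 °C; MeOH, then aq. KNaC4H4O6, 25 °C
Reagents that add atoms: water, O
Why: DIBAL reduction at −78 °C should take the vinylogous formyl group to the primary allylic alcohol (as in the reduction of 2-C-formyl glycals) and stop at the N-aluminated aldimine for the nitrile, which the tartrate work-up hydrolyses to the aldehyde, while silyl acetal, enol ether and alkyne are inert and no stereocentre is touched.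

Step 6
Reactants: 12 (1S,3R)-3-[(2S,3R,4R)-2-{[tert-butyl(dimethyl)silyl]oxy}-3-ethynyl-5-(hydroxymethyl)-3,4-dihydro-2H-pyran-4-yl]-2,2-dimethylcyclopropane-1-carbaldehyde
Product: 14 [(2S,3R,4R)-2-acetoxy-3-ethynyl-4-[(1R,3S)-3-formyl-2,2-dimethylcyclopropyl]-3,4-dihydro-2H-pyran-5-yl]methyl acetate, via silyl acetal monoacetate 13 (not isolated)
Conditions: Ac2O (6 equiv), Et3N (4 equiv), DMAP (0.1 equiv), THF, 0 °C; then Bu4N[Ph3SiF2] (1.2 equiv), −78 → −40 °C
Reagents that add atoms: acetic anhydride, CC(=O)OC(C)=O
Why: DMAP-catalysed acetylation of the allylic alcohol is followed by fluoride-triggered cleavage of the anomeric silyl ether, whose lactolate is acetylated by the acylpyridinium salt at low temperature faster than it can ring-open (one-pot desilylation–acylation of anomeric silyl ethers as practised for glycosyl esters), so that the acetal configuration set in step 4 should be retained.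

Step 7
Reactants: 14 [(2S,3R,4R)-2-acetoxy-3-ethynyl-4-[(1R,3S)-3-formyl-2,2-dimethylcyclopropyl]-3,4-dihydro-2H-pyran-5-yl]methyl acetate
Product: 15 [(2S,3R,4R)-2-acetoxy-3-[1-(tert-butylsulfanyl)-3-oxoprop-1-en-2-yl]-4-[(1R,3S)-3-formyl-2,2-dimethylcyclopropyl]-3,4-dihydro-2H-pyran-5-yl]methyl acetate (E/Z mixture)
Conditions: tBuSH (5 equiv), CO (80 atm), AIBN (0.2 equiv), benzene (0.05 M), 90 °C
Reagents that add atoms: 2-methylpropane-2-thiol, CC(C)(C)S; carbon monoxide, [C-]#[O+]
Why: Thiyl-radical-mediated thioformylation of a terminal alkyne (radical carbonylation): tBuS• adds to the terminal carbon, the resulting vinyl radical captures CO and the unsaturated acyl radical takes hydrogen from the thiol, which places sulfur on the terminal and the formyl group on the internal carbon, while the excess thiol returns hydrogen to any acyl radical formed at the cyclopropyl aldehyde before it can cyclise, no stereocentre is formed and the alkene geometry is irrelevant for step 8.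

Step 8
Reactants: 15 [(2S,3R,4R)-2-acetoxy-3-[1-(tert-butylsulfanyl)-3-oxoprop-1-en-2-yl]-4-[(1R,3S)-3-formyl-2,2-dimethylcyclopropyl]-3,4-dihydro-2H-pyran-5-yl]methyl acetate
Product: 16 CNP0263020.2 (the target tricycle)
Conditions: tBuON=NOtBu (0.1 equiv), tBuSH (0.05 equiv), benzene (0.005 M), 60 °C, slow Ar purge
Reagents that add atoms: none
Why: Proposed new method: a thiyl-radical relay in which tBuS• (from the initiator and a trace of tBuSH) abstracts the formyl hydrogen of the cyclopropanecarbaldehyde, the σ-acyl radical adds to the sulfur-bearing β-carbon of the enal, and the α-formyl radical so formed expels tBuS• by β-fragmentation, which restores the C=C bond as the ring 2-ene-1,4-dione and carries the chain; the net loss of tBuSH joins two carbons that are both acceptor positions in the product. The closest known reactions are thiol-catalysed (polarity-reversal) acyl-radical cyclisations of alkenals to cyclic ketones, 7-endo cyclisations of acyl radicals onto the β-carbon of α-substituted acrylic acceptors, and radical addition–fragmentation of vinyl and allyl sulfides. The cycloheptenone closes in the 7-endo-trig mode, the alternative 6-exo attack having to occur at the fully substituted and electronically mismatched α-carbon of the enal. No stereocentre is created (the radical-bearing carbon becomes sp2), the four ring-fusion centres are those fixed in steps 1 and 4, and only their cis arrangement on both small rings allows closure. The step needs the acyl radical to choose the enal over the enol ether five atoms away and not to lose CO: the nucleophilic acyl radical is polarity-matched with the enal, the preferred rotamer about the cyclopropyl–pyranyl bond (pyran C4–H over the cyclopropane) turns the enol ether towards the CMe2 side and the sulfanyl enal towards the acyl carbon, and a cyclopropanecarbonyl radical decarbonylates very slowly. Hydrogen abstraction from the enal formyl group is reversible and unproductive, high dilution suppresses intermolecular addition, and purging the volatile tBuSH prevents its re-addition to the product.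

**Compound list**

1 | (1S,5R)-6,6-dimethyl-3-oxabicyclo[3.1.0]hexan-2-one | O=C1[C@H]2[C@@H](CO1)C2(C)C | starting material
2 | (1S,3R)-3-(hydroxymethyl)-2,2-dimethylcyclopropane-1-carboxamide | OC[C@@H]1[C@H](C(N)=O)C1(C)C | intermediate
3 | (1S,3R)-3-(hydroxymethyl)-2,2-dimethylcyclopropane-1-carbonitrile | OC[C@@H]1[C@H](C#N)C1(C)C | intermediate
4 | (1S,3R)-3-formyl-2,2-dimethylcyclopropane-1-carbonitrile | O=C[C@@H]1[C@H](C#N)C1(C)C | intermediate
5 | but-3-yn-1-ol | C#CCCO | starting material
6 | but-3-ynal | C#CCC=O | intermediate
7 | tert-butyl[(1Z)-but-1-en-3-yn-1-yloxy]dimethylsilane | C#C/C=C\O[Si](C)(C)C(C)(C)C | intermediate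
8 | malondialdehyde tetrabutylammonium salt (tetrabutylammonium 3-oxoprop-1-en-1-olate) | [O-]C=CC=O.CCCC[N+](CCCC)(CCCC)CCCC | starting material
9 | (1S,3R)-3-(2-formyl-3-oxoprop-1-en-1-yl)-2,2-dimethylcyclopropane-1-carbonitrile | O=CC(C=O)=C[C@@H]1[C@H](C#N)C1(C)C | intermediate
10 | (1S,3R)-3-[(2S,3R,4R)-2-{[tert-butyl(dimethyl)silyl]oxy}-3-ethynyl-5-formyl-3,4-dihydro-2H-pyran-4-yl]-2,2-dimethylcyclopropane-1-carbonitrile | O=CC1=CO[C@@H](O[Si](C)(C)C(C)(C)C)[C@@H](C#C)[C@H]1[C@@H]2[C@H](C#N)C2(C)C | intermediate
11 | {(2S,3R,4R)-2-{[tert-butyl(dimethyl)silyl]oxy}-3-ethynyl-4-[(1R,3S)-3-(iminomethyl)-2,2-dimethylcyclopropyl]-3,4-dihydro-2H-pyran-5-yl}methanol | OCC1=CO[C@@H](O[Si](C)(C)C(C)(C)C)[C@@H](C#C)[C@H]1[C@@H]2[C@H](C=N)C2(C)C | intermediate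
12 | (1S,3R)-3-[(2S,3R,4R)-2-{[tert-butyl(dimethyl)silyl]oxy}-3-ethynyl-5-(hydroxymethyl)-3,4-dihydro-2H-pyran-4-yl]-2,2-dimethylcyclopropane-1-carbaldehyde | OCC1=CO[C@@H](O[Si](C)(C)C(C)(C)C)[C@@H](C#C)[C@H]1[C@@H]2[C@H](C=O)C2(C)C | intermediate
13 | [(2S,3R,4R)-2-{[tert-butyl(dimethyl)silyl]oxy}-3-ethynyl-4-[(1R,3S)-3-formyl-2,2-dimethylcyclopropyl]-3,4-dihydro-2H-pyran-5-yl]methyl acetate | CC(=O)OCC1=CO[C@@H](O[Si](C)(C)C(C)(C)C)[C@@H](C#C)[C@H]1[C@@H]2[C@H](C=O)C2(C)C | intermediate
14 | [(2S,3R,4R)-2-acetoxy-3-ethynyl-4-[(1R,3S)-3-formyl-2,2-dimethylcyclopropyl]-3,4-dihydro-2H-pyran-5-yl]methyl acetate | CC(=O)OCC1=CO[C@@H](OC(C)=O)[C@@H](C#C)[C@H]1[C@@H]2[C@H](C=O)C2(C)C | intermediate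
15 | [(2S,3R,4R)-2-acetoxy-3-[1-(tert-butylsulfanyl)-3-oxoprop-1-en-2-yl]-4-[(1R,3S)-3-formyl-2,2-dimethylcyclopropyl]-3,4-dihydro-2H-pyran-5-yl]methyl acetate (E/Z mixture) | CC(=O)OCC1=CO[C@@H](OC(C)=O)[C@@H](C(C=O)=CSC(C)(C)C)[C@H]1[C@@H]2[C@H](C=O)C2(C)C | intermediate
16 | CNP0263020.2: dihydropyran (acetal carbon C2 with OAc, S; C3, R; C4, R; C5 with CH2OAc; C6 =CH–O) cis-fused through C3–C4 to a cycloheptenone that carries the formyl group on the alkene carbon bound to C3 and the ketone next to a cis-fused gem-dimethylcyclopropane (CH next to C=O, S; CH next to C4, R), cyclopropane anti to the pyran | CC(=O)OCC1=CO[C@@H](OC(C)=O)[C@H]2C(C=O)=CC(=O)[C@H]3[C@@H]([C@@H]12)C3(C)C | target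

**Step count and risks**

Total step count: 8. Longest linear sequence: 7 steps (1 → 3 → 4 → 10 → 12 → 14 → 15 → 16); step 3 is a one-step branch.

Risk 1, step 8 (the proposed new method). The chain may not propagate at high dilution because thiyl radicals dimerise before they abstract the formyl hydrogen. The acyl radical may also add to the enol ether or fragment the cyclopropane, or the thiol may add back to the enedione. The fallback uses known tin-hydride chemistry on a selenoester and sets out from 14. Chlorite oxidation (NaClO2, NaH2PO4, 2-methylbut-2-ene, tBuOH/H2O) of the cyclopropanecarbaldehyde gives the cyclopropanecarboxylic acid F1. (PhSe)2 and Bu3P convert it into the Se-phenyl selenoester F2. Thioformylation under the conditions of step 7 gives the sulfanyl-enal selenoester F3. Slow addition of Bu3SnH with AIBN in dilute benzene at 80 °C then generates the acyl radical irreversibly by selenium abstraction. The established 7-endo cyclisation of selenoester-derived acyl radicals onto the β-carbon of an α-substituted acrylic acceptor, followed by β-fragmentation of tBuS• (reduced by Bu3SnH), comes back to the route at 16.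

Risk 2, step 7. The vinyl radical may be quenched by the thiol before it captures CO (plain hydrothiolation), or may shift a hydrogen intramolecularly. The acyl radical of the cyclopropyl aldehyde may also cyclise onto the alkyne. The fallback is polar and needs no CO; it sets out from 14. Anti-Markovnikov hydration of the terminal alkyne with [CpRu(MeCN)3]PF6 and 5,5′-bis(trifluoromethyl)-2,2′-bipyridine in aqueous acetone gives the dialdehyde F4. This is treated at once with N,N-dimethylformamide dimethyl acetal, which aminomethylenates the only enolisable aldehyde to the enaminal F5. Acid-catalysed amine–thiol exchange with tBuSH (AcOH, CH2Cl2) comes back to the route at 15.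

Risk 3, step 4. Endo/exo or facial discrimination may be poor, the E isomer of 7 may leak through, or a stepwise Mukaiyama–Michael pathway with silyl transfer may give the ring-opened adduct. The fallback moves from substrate control to catalyst control and sets out from 4. Compound 9 is prepared and isolated without 7, then combined with 7 at −78 °C under chelation catalysis by Cu(OTf)2 and a tert-butyl bis(oxazoline) ligand. The 1,3-dialdehyde binds the divalent copper in a bidentate way, the known mode for endo-selective oxadiene cycloadditions of enol ethers, and the ligand antipode is chosen to match the substrate bias. The path comes back at 10 and makes no new compound (F0).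

Further compounds
F1 | step 8 | (1S,3R)-3-[(2S,3R,4R)-2-acetoxy-5-(acetoxymethyl)-3-ethynyl-3,4-dihydro-2H-pyran-4-yl]-2,2-dimethylcyclopropane-1-carboxylic acid | CC(=O)OCC1=CO[C@@H](OC(C)=O)[C@@H](C#C)[C@H]1[C@@H]2[C@H](C(=O)O)C2(C)C
F2 | step 8 | Se-phenyl (1S,3R)-3-[(2S,3R,4R)-2-acetoxy-5-(acetoxymethyl)-3-ethynyl-3,4-dihydro-2H-pyran-4-yl]-2,2-dimethylcyclopropane-1-carboselenoate | CC(=O)OCC1=CO[C@@H](OC(C)=O)[C@@H](C#C)[C@H]1[C@@H]2[C@H](C(=O)[Se]c3ccccc3)C2(C)C
F3 | step 8 | Se-phenyl (1S,3R)-3-[(2S,3R,4R)-2-acetoxy-5-(acetoxymethyl)-3-[1-(tert-butylsulfanyl)-3-oxoprop-1-en-2-yl]-3,4-dihydro-2H-pyran-4-yl]-2,2-dimethylcyclopropane-1-carboselenoate | CC(=O)OCC1=CO[C@@H](OC(C)=O)[C@@H](C(C=O)=CSC(C)(C)C)[C@H]1[C@@H]2[C@H](C(=O)[Se]c3ccccc3)C2(C)C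
F4 | step 7 | [(2S,3S,4R)-2-acetoxy-4-[(1R,3S)-3-formyl-2,2-dimethylcyclopropyl]-3-(2-oxoethyl)-3,4-dihydro-2H-pyran-5-yl]methyl acetate | CC(=O)OCC1=CO[C@@H](OC(C)=O)[C@@H](CC=O)[C@H]1[C@@H]2[C@H](C=O)C2(C)C
F5 | step 7 | [(2S,3R,4R)-2-acetoxy-3-[1-(dimethylamino)-3-oxoprop-1-en-2-yl]-4-[(1R,3S)-3-formyl-2,2-dimethylcyclopropyl]-3,4-dihydro-2H-pyran-5-yl]methyl acetate | CC(=O)OCC1=CO[C@@H](OC(C)=O)[C@@H](C(C=O)=CN(C)C)[C@H]1[C@@H]2[C@H](C=O)C2(C)C
F0 | step 4 | none | none
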